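**Retrosynthetic overview**

1. 26 ⇒ 20 + 23: C3–aroyl bond by acylation of the C3 vinyllithium; the methyl enol ether and both silyl ethers are removed in the last step.
2. 20 ⇒ 17 + 18: C5–geranyl bond by bridgehead lithiation and alkylation.
3. 16 ⇒ 13 + 14: C4–C5 and C1–C2 bonds by Effenberger annulation with malonyl dichloride. Ring order: ring A (the cyclohexanone, bought as 1) first, ring B (C1–C2–C3–C4–C5–C9) closed onto it here, the arene brought in intact.
4. 13 ⇒ 6 ⇒ 4: C1 prenyl by enolate alkylation, C8 gem-dimethyl by conjugate methylation, carbonyl position by Stork–Danheiser transposition.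
5. 4 ⇒ 1 + 2: the C7 stereocentre by a new palladium-catalysed enantioselective α′-prenylation (the proposed new step); C1 and C5 follow from C7 in line 3.

Assumption: the target is one enol tautomer of a rapidly equilibrating β-triketone, so the route delivers that equilibrium mixture; bicyclic compounds carry the target's locants (C1 = prenyl-bearing bridgehead next to C8 with the two methyl groups, C5 = other bridgehead, C9 = bridging ketone).

**Route**

Step 1
Reactants: 1 3-ethoxycyclohex-2-en-1-one; 2 3-methylbut-2-en-1-yl acetate (prenyl acetate)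
Product: 4 (S)-3-ethoxy-6-(3-methylbut-2-en-1-yl)cyclohex-2-en-1-one, via lithium dienolate 3 (not isolated)
Conditions: LiN(i-Pr)2 (1.05 equiv), THF, −78 °C; then added to [Pd(η3-C3H5)Cl]2 (2.5 mol %), (R,R)-DACH-phenyl Trost ligand (7.5 mol %), 2 (1.2 equiv), THF, −78 → −30 °C
Reagents that add atoms: none
Why: Proposed new method: zerovalent palladium ionises prenyl acetate to a cationic 1,1-dimethylallyl–palladium complex held in the chiral pocket of the diamide-bisphosphine ligand, and the cross-conjugated lithium α′-dienolate 3 attacks it from outside the metal at the unsubstituted CH2 terminus (hence linear prenyl, not reverse prenyl) with one enolate face shielded by the ligand, so that C6 (later C7 of the target) is set as S by catalyst control (the mirror-image ligand is taken if the sense of induction proves opposite), while low temperature and the absence of excess base keep the new tertiary α-centre from proton exchange with unreacted enolate; the closest known reaction type is the palladium-catalysed asymmetric allylic alkylation (Tsuji–Trost) of simple ketone enolates and enol carbonates to α-allyl ketones, which has not been shown for vinylogous-ester α′-enolates or for linear prenylation at an α-tertiary centre.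

Step 2
Reactants: 4 (S)-3-ethoxy-6-(3-methylbut-2-en-1-yl)cyclohex-2-en-1-one
Product: 6 (S)-3-methyl-4-(3-methylbut-2-en-1-yl)cyclohex-2-en-1-one, via lithium alkoxide 5 (not isolated)
Conditions: MeLi, Et2O, −78 → 0 °C; then 1 M HCl, rt
Reagents that add atoms: methyllithium, [Li]C; water, O
Why: Stork–Danheiser transposition, in which MeLi adds 1,2 to the vinylogous-ester carbonyl and aqueous acid hydrolyses the enol ether and dehydrates the β-hydroxy ketone to the transposed enone; the stereocentre (now C4) takes no part and is stable to brief dilute acid.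

Step 3
Reactants: 6 (S)-3-methyl-4-(3-methylbut-2-en-1-yl)cyclohex-2-en-1-one
Product: 8 (S)-[(3,3-dimethyl-4-(3-methylbut-2-en-1-yl)cyclohex-1-en-1-yl)oxy]trimethylsilane, via bromomagnesium enolate 7 (not isolated)
Conditions: MeMgBr, CuBr·SMe2 (10 mol %), TMSCl, DMPU, THF, −78 → −40 °C
Reagents that add atoms: methylmagnesium bromide, C[Mg]Br; chlorotrimethylsilane, C[Si](C)(C)Cl
Why: Copper-catalysed conjugate addition of the methyl Grignard reagent, accelerated by TMSCl, builds the C3 gem-dimethyl carbon (not a stereocentre) and the enolate is trapped regiospecifically on the C2 side as its silyl enol ether; C4 is untouched.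

Step 4
Reactants: 8 (S)-[(3,3-dimethyl-4-(3-methylbut-2-en-1-yl)cyclohex-1-en-1-yl)oxy]trimethylsilane; 9 1-bromo-3-methylbut-2-ene (prenyl bromide)
Product: 11 (4S)-3,3-dimethyl-2,4-bis(3-methylbut-2-en-1-yl)cyclohexan-1-one (C2 epimers), via lithium enolate 10 (not isolated)
Conditions: MeLi, THF, 0 °C → rt; then 9, DMPU, −78 → 0 °C
Reagents that add atoms: none
Why: MeLi cleaves the Si–O bond to release the regiodefined lithium enolate, which is C-alkylated at C2 by the allylic bromide (SN2 enolate alkylation); the new C2 centre forms as an epimer mixture, which is harmless because this carbon is enolised and set again in step 6.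

Step 5
Reactants: 11 (4S)-3,3-dimethyl-2,4-bis(3-methylbut-2-en-1-yl)cyclohexan-1-one (C2 epimers)
Product: 13 {[(4R)-5,5-dimethyl-4,6-bis(3-methylbut-2-en-1-yl)cyclohex-1-en-1-yl]oxy}trimethylsilane, via lithium enolate 12 (not isolated)
Conditions: LiN(i-Pr)2, THF, −78 °C; then TMSCl, Et3N, −78 → 0 °C
Reagents that add atoms: chlorotrimethylsilane, C[Si](C)(C)Cl
Why: Kinetic deprotonation by the hindered amide base removes a hydrogen of the unhindered C6 methylene, not the tertiary neopentyl C2 hydrogen, and O-silylation stores the less substituted enolate (regioselective silyl enol ether formation); the descriptor at C4 changes by priority only.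

Step 6
Reactants: 13 {[(4R)-5,5-dimethyl-4,6-bis(3-methylbut-2-en-1-yl)cyclohex-1-en-1-yl]oxy}trimethylsilane; 14 propanedioyl dichloride (malonyl dichloride)
Product: 16 (1R,5S,7R)-4-hydroxy-8,8-dimethyl-1,7-bis(3-methylbut-2-en-1-yl)bicyclo[3.3.1]non-3-ene-2,9-dione, via keto acid chloride 15 (not isolated)
Conditions: 14 (2 equiv), Et2O, −20 °C → rt; then KOH (aq), BnEt3NCl (cat.), rt; then 1 M HCl
Reagents that add atoms: none
Why: Effenberger α,α′-annulation, in which the silyl enol ether is C-acylated by one acid chloride group and the β-keto acid chloride 15 then enolises towards the prenyl-bearing carbon and is C-acylated intramolecularly; the three-carbon bridge can only span the two α-carbons diaxially and ring closure runs through the chair with the C7 prenyl group equatorial (exo, cis to the C1 prenyl group), the first-formed acyl centre being epimerisable, so C1 and C5 are both set from C7.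

Step 7
Reactants: 16 (1R,5S,7R)-4-hydroxy-8,8-dimethyl-1,7-bis(3-methylbut-2-en-1-yl)bicyclo[3.3.1]non-3-ene-2,9-dione
Product: 17 (1R,5S,7R)-2-methoxy-8,8-dimethyl-1,7-bis(3-methylbut-2-en-1-yl)bicyclo[3.3.1]non-2-ene-4,9-dione
Conditions: Me2SO4, K2CO3, acetone, reflux
Reagents that add atoms: dimethyl sulfate, COS(=O)(=O)OC
Why: O-alkylation of the cyclic β-diketone enolate (vinylogous ester formation) gives both enol ethers, of which the 2-methoxy isomer 17 (ketone next to the bridgehead C–H) is separated and the 4-methoxy isomer is hydrolysed back to 16 with LiOH and recycled; no stereocentre is touched.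

Step 8
Reactants: 17 (1R,5S,7R)-2-methoxy-8,8-dimethyl-1,7-bis(3-methylbut-2-en-1-yl)bicyclo[3.3.1]non-2-ene-4,9-dione; 18 (2E)-1-bromo-3,7-dimethylocta-2,6-diene (geranyl bromide)
Product: 20 (1R,5S,7R)-5-[(2E)-3,7-dimethylocta-2,6-dien-1-yl]-2-methoxy-8,8-dimethyl-1,7-bis(3-methylbut-2-en-1-yl)bicyclo[3.3.1]non-2-ene-4,9-dione, via bridgehead organolithium 19 (not isolated)
Conditions: LiN(i-Pr)2, THF, −78 °C; then 18, −78 → 0 °C
Reagents that add atoms: none
Why: Bridgehead lithiation at the α′-position of the vinylogous ester (C5, next to the C4 ketone) gives a carbanion that the bicycle keeps pyramidal, and it is alkylated by the allylic bromide with retention (bridgehead substitution), so C5 becomes quaternary with the configuration fixed by the ring system.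

Step 9
Reactants: 21 3,4-dihydroxybenzoic acid
Product: 22 tert-butyldimethylsilyl 3,4-bis[(tert-butyldimethylsilyl)oxy]benzoate
Conditions: TBSCl (3.3 equiv), imidazole, DMF, rt
Reagents that add atoms: tert-butyldimethylsilyl chloride, CC(C)(C)[Si](C)(C)Cl
Why: Imidazole-mediated silylation of both phenols and the acid (silyl ether and silyl ester formation) masks every acidic hydrogen of the aroyl fragment.

Step 10
Reactants: 22 tert-butyldimethylsilyl 3,4-bis[(tert-butyldimethylsilyl)oxy]benzoate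
Product: 23 3,4-bis[(tert-butyldimethylsilyl)oxy]benzoyl chloride
Conditions: (COCl)2, DMF (cat.), CH2Cl2, 0 °C → rt
Reagents that add atoms: oxalyl chloride, O=C(Cl)C(=O)Cl
Why: Oxalyl chloride with catalytic DMF (Vilsmeier-type activation) converts the silyl ester directly into the acid chloride under neutral conditions that leave the aryl silyl ethers intact.

Step 11
Reactants: 20 (1R,5S,7R)-5-[(2E)-3,7-dimethylocta-2,6-dien-1-yl]-2-methoxy-8,8-dimethyl-1,7-bis(3-methylbut-2-en-1-yl)bicyclo[3.3.1]non-2-ene-4,9-dione; 23 3,4-bis[(tert-butyldimethylsilyl)oxy]benzoyl chloride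
Product: 25 (1R,5R,7R)-3-{3,4-bis[(tert-butyldimethylsilyl)oxy]benzoyl}-5-[(2E)-3,7-dimethylocta-2,6-dien-1-yl]-2-methoxy-8,8-dimethyl-1,7-bis(3-methylbut-2-en-1-yl)bicyclo[3.3.1]non-2-ene-4,9-dione, via vinyllithium 24 (not isolated)
Conditions: lithium 2,2,6,6-tetramethylpiperidide, THF, −78 °C; then 23, −78 °C → rt
Reagents that add atoms: none
Why: With both bridgeheads quaternary the hindered amide base removes the only acidic hydrogen, the C3 vinylic one flanked by the carbonyl and methoxy groups (directed vinylic lithiation), and the vinyllithium is acylated by the acid chloride (addition–elimination); stereocentres, silyl ethers and olefins are untouched and the descriptor at C5 changes by priority only.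

Step 12
Reactants: 25 (1R,5R,7R)-3-{3,4-bis[(tert-butyldimethylsilyl)oxy]benzoyl}-5-[(2E)-3,7-dimethylocta-2,6-dien-1-yl]-2-methoxy-8,8-dimethyl-1,7-bis(3-methylbut-2-en-1-yl)bicyclo[3.3.1]non-2-ene-4,9-dione
Product: 26 (1S,5S,7R)-3-(3,4-dihydroxybenzoyl)-5-[(2E)-3,7-dimethylocta-2,6-dien-1-yl]-4-hydroxy-8,8-dimethyl-1,7-bis(3-methylbut-2-en-1-yl)bicyclo[3.3.1]non-3-ene-2,9-dione (CNP0160101.3)
Conditions: LiOH, 1,4-dioxane/H2O (degassed), 90 °C; then 1 M HCl
Reagents that add atoms: lithium hydroxide, [Li+].[OH-]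
Why: Hydroxide adds to C2 of the vinylogous ester and expels methoxide (addition–elimination hydrolysis) and cleaves both aryl silyl ethers at silicon, the product resting as its triketone enolate and catecholate until acidification; oxygen is excluded for the catechol, and no stereocentre or olefin is affected (descriptors at C1 and C5 change by priority only).

**Compound list**

1 | 3-ethoxycyclohex-2-en-1-one | CCOC1=CC(=O)CCC1 | starting material
2 | 3-methylbut-2-en-1-yl acetate (prenyl acetate) | CC(=O)OCC=C(C)C | starting material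
3 | lithium 5-ethoxycyclohexa-1,5-dien-1-olate (α′-dienolate of 1) | [Li]OC1=CCCC(OCC)=C1 | intermediate
4 | (S)-3-ethoxy-6-(3-methylbut-2-en-1-yl)cyclohex-2-en-1-one | CCOC1=CC(=O)[C@H](CC=C(C)C)CC1 | intermediate
5 | lithium (6S)-3-ethoxy-1-methyl-6-(3-methylbut-2-en-1-yl)cyclohex-2-en-1-olate (C1 epimers) | CCOC1=CC(C)(O[Li])[C@H](CC=C(C)C)CC1 | intermediate
6 | (S)-3-methyl-4-(3-methylbut-2-en-1-yl)cyclohex-2-en-1-one | O=C1CC[C@@H](CC=C(C)C)C(C)=C1 | intermediate
7 | bromomagnesium (S)-3,3-dimethyl-4-(3-methylbut-2-en-1-yl)cyclohex-1-en-1-olate | Br[Mg]OC1=CC(C)(C)[C@H](CC=C(C)C)CC1 | intermediate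
8 | (S)-[(3,3-dimethyl-4-(3-methylbut-2-en-1-yl)cyclohex-1-en-1-yl)oxy]trimethylsilane | C[Si](C)(C)OC1=CC(C)(C)[C@H](CC=C(C)C)CC1 | intermediate
9 | 1-bromo-3-methylbut-2-ene (prenyl bromide) | CC(C)=CCBr | starting material
10 | lithium (S)-3,3-dimethyl-4-(3-methylbut-2-en-1-yl)cyclohex-1-en-1-olate | [Li]OC1=CC(C)(C)[C@H](CC=C(C)C)CC1 | intermediate
11 | (4S)-3,3-dimethyl-2,4-bis(3-methylbut-2-en-1-yl)cyclohexan-1-one (C2 epimers) | O=C1CC[C@@H](CC=C(C)C)C(C)(C)C1CC=C(C)C | intermediate
12 | lithium (4R)-5,5-dimethyl-4,6-bis(3-methylbut-2-en-1-yl)cyclohex-1-en-1-olate (C6 epimers) | [Li]OC1=CC[C@@H](CC=C(C)C)C(C)(C)C1CC=C(C)C | intermediate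
13 | {[(4R)-5,5-dimethyl-4,6-bis(3-methylbut-2-en-1-yl)cyclohex-1-en-1-yl]oxy}trimethylsilane (C6 epimers) | C[Si](C)(C)OC1=CC[C@@H](CC=C(C)C)C(C)(C)C1CC=C(C)C | intermediate
14 | propanedioyl dichloride (malonyl dichloride) | O=C(Cl)CC(=O)Cl | starting material
15 | 3-[(5R)-4,4-dimethyl-3,5-bis(3-methylbut-2-en-1-yl)-2-oxocyclohexyl]-3-oxopropanoyl chloride (C1 and C3 of the ring as epimers) | O=C(Cl)CC(=O)C1C[C@@H](CC=C(C)C)C(C)(C)C(CC=C(C)C)C1=O | intermediate
16 | (1R,5S,7R)-4-hydroxy-8,8-dimethyl-1,7-bis(3-methylbut-2-en-1-yl)bicyclo[3.3.1]non-3-ene-2,9-dione (C7 prenyl exo) | [C@H]12C[C@@H](CC=C(C)C)C(C)(C)[C@](CC=C(C)C)(C(=O)C=C1O)C2=O | intermediate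
17 | (1R,5S,7R)-2-methoxy-8,8-dimethyl-1,7-bis(3-methylbut-2-en-1-yl)bicyclo[3.3.1]non-2-ene-4,9-dione | [C@H]12C[C@@H](CC=C(C)C)C(C)(C)[C@](CC=C(C)C)(C(OC)=CC1=O)C2=O | intermediate
18 | (2E)-1-bromo-3,7-dimethylocta-2,6-diene (geranyl bromide) | CC(C)=CCC/C(C)=C/CBr | starting material
19 | C5 bridgehead lithio derivative of 17 | [Li][C@]12C[C@@H](CC=C(C)C)C(C)(C)[C@](CC=C(C)C)(C(OC)=CC1=O)C2=O | intermediate
20 | (1R,5S,7R)-5-[(2E)-3,7-dimethylocta-2,6-dien-1-yl]-2-methoxy-8,8-dimethyl-1,7-bis(3-methylbut-2-en-1-yl)bicyclo[3.3.1]non-2-ene-4,9-dione | CC(C)=CCC/C(C)=C/C[C@]12C[C@@H](CC=C(C)C)C(C)(C)[C@](CC=C(C)C)(C(OC)=CC1=O)C2=O | intermediate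
21 | 3,4-dihydroxybenzoic acid | OC(=O)c1ccc(O)c(O)c1 | starting material
22 | tert-butyldimethylsilyl 3,4-bis[(tert-butyldimethylsilyl)oxy]benzoate | CC(C)(C)[Si](C)(C)OC(=O)c1ccc(O[Si](C)(C)C(C)(C)C)c(O[Si](C)(C)C(C)(C)C)c1 | intermediate
23 | 3,4-bis[(tert-butyldimethylsilyl)oxy]benzoyl chloride | ClC(=O)c1ccc(O[Si](C)(C)C(C)(C)C)c(O[Si](C)(C)C(C)(C)C)c1 | intermediate
24 | C3 vinyllithium derived from 20 | CC(C)=CCC/C(C)=C/C[C@]12C[C@@H](CC=C(C)C)C(C)(C)[C@](CC=C(C)C)(C(OC)=C([Li])C1=O)C2=O | intermediate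
25 | (1R,5R,7R)-3-{3,4-bis[(tert-butyldimethylsilyl)oxy]benzoyl}-5-[(2E)-3,7-dimethylocta-2,6-dien-1-yl]-2-methoxy-8,8-dimethyl-1,7-bis(3-methylbut-2-en-1-yl)bicyclo[3.3.1]non-2-ene-4,9-dione | CC(C)=CCC/C(C)=C/C[C@]12C[C@@H](CC=C(C)C)C(C)(C)[C@](CC=C(C)C)(C(OC)=C(C(=O)c3ccc(O[Si](C)(C)C(C)(C)C)c(O[Si](C)(C)C(C)(C)C)c3)C1=O)C2=O | intermediate
26 | (1S,5S,7R)-3-(3,4-dihydroxybenzoyl)-5-[(2E)-3,7-dimethylocta-2,6-dien-1-yl]-4-hydroxy-8,8-dimethyl-1,7-bis(3-methylbut-2-en-1-yl)bicyclo[3.3.1]non-3-ene-2,9-dione (CNP0160101.3) | CC(C)=CCC/C(C)=C/C[C@]12C[C@@H](CC=C(C)C)C(C)(C)[C@](CC=C(C)C)(C(=O)C(C(=O)c3ccc(O)c(O)c3)=C1O)C2=O | target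

**Step count and risks**

Total step count: 12. Longest linear sequence: 10 steps (steps 1 to 8, then 11 and 12); steps 9 and 10 make the aroyl chloride that joins in step 11.

The three steps most likely to fail:

Step 1 (the proposed new prenylation; risks are low enantiomeric excess, the reverse-prenyl isomer and bis-alkylation). The fallback uses known auxiliary chemistry, sets out from 9 and comes back to the route at 6. Cyclohexanone is condensed with (S)-1-amino-2-(methoxymethyl)pyrrolidine to give (S)-N-cyclohexylidene-2-(methoxymethyl)pyrrolidin-1-amine F1. LiN(i-Pr)2 in THF and then 9 at −95 °C (Enders azaenolate alkylation) give (S)-2-(methoxymethyl)-N-[(2S)-2-(3-methylbut-2-en-1-yl)cyclohexylidene]pyrrolidin-1-amine F2. Two-phase cleavage with aqueous oxalic acid releases (S)-2-(3-methylbut-2-en-1-yl)cyclohexan-1-one F3 without racemisation. LiN(i-Pr)2 and TMSCl at −78 °C give the kinetic enol ether (S)-trimethyl{[6-(3-methylbut-2-en-1-yl)cyclohex-1-en-1-yl]oxy}silane F4. Pd(OAc)2 in MeCN (Saegusa–Ito oxidation) gives (S)-6-(3-methylbut-2-en-1-yl)cyclohex-2-en-1-one F5. MeLi adds to the carbonyl to give (6S)-1-methyl-6-(3-methylbut-2-en-1-yl)cyclohex-2-en-1-ol F6. Pyridinium chlorochromate, [C5H5NH][CrO3Cl], then effects the oxidative 1,3-transposition to 6, and the route continues with step 3.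

Step 6 (Effenberger annulation; modest yields and competing O-acylation are usual). The fallback builds ring B at a lower oxidation level and oxidises afterwards; it sets out from 11 and comes back at 16. Ketone 11 and pyrrolidine (TiCl4, toluene) give the less substituted enamine 1-[(4R)-5,5-dimethyl-4,6-bis(3-methylbut-2-en-1-yl)cyclohex-1-en-1-yl]pyrrolidine F7. Acryloyl chloride in refluxing MeCN followed by aqueous work-up (enamine α,α′-annulation: C-alkylation at the unhindered carbon, then ketene acylation at the prenyl-bearing carbon) gives (1R,5R,7R)-8,8-dimethyl-1,7-bis(3-methylbut-2-en-1-yl)bicyclo[3.3.1]nonane-2,9-dione F8. IBX in DMSO at 70 °C dehydrogenates C3–C4 to (1R,5S,7R)-8,8-dimethyl-1,7-bis(3-methylbut-2-en-1-yl)bicyclo[3.3.1]non-3-ene-2,9-dione F9. Wacker-type oxidation of the enone β-carbon (Na2PdCl4 cat., t-BuOOH, AcOH/H2O, 50 °C) then gives 16.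

Step 8 (bridgehead geranylation; it needs the 2-methoxy regioisomer from step 7 and a hindered bridgehead anion that competes with C3 lithiation). The fallback puts the geranyl group in before the annulation, so neither a bridgehead anion nor a particular enol-ether isomer is needed; it sets out from 11 and comes back at 20. LiN(i-Pr)2 and then 18 alkylate 11 at C6 to give (4R)-6-[(2E)-3,7-dimethylocta-2,6-dien-1-yl]-3,3-dimethyl-2,4-bis(3-methylbut-2-en-1-yl)cyclohexan-1-one F10. LiN(i-Pr)2 and TMSCl give {[(4R)-2-[(2E)-3,7-dimethylocta-2,6-dien-1-yl]-5,5-dimethyl-4,6-bis(3-methylbut-2-en-1-yl)cyclohex-1-en-1-yl]oxy}trimethylsilane F11. Annulation with 14 and then KOH/BnEt3NCl, now forming both quaternary bridgeheads, gives (1R,5S,7R)-5-[(2E)-3,7-dimethylocta-2,6-dien-1-yl]-4-hydroxy-8,8-dimethyl-1,7-bis(3-methylbut-2-en-1-yl)bicyclo[3.3.1]non-3-ene-2,9-dione F12. Me2SO4 and K2CO3 in acetone then give 20 (its 4-methoxy isomer is recycled by LiOH hydrolysis).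

**Further compounds**

F1 | step 1 | (S)-N-cyclohexylidene-2-(methoxymethyl)pyrrolidin-1-amine | COC[C@@H]1CCCN1N=C1CCCCC1
F2 | step 1 | (S)-2-(methoxymethyl)-N-[(2S)-2-(3-methylbut-2-en-1-yl)cyclohexylidene]pyrrolidin-1-amine (C=N geometry not fixed) | COC[C@@H]1CCCN1N=C1CCCC[C@H]1CC=C(C)C
F3 | step 1 | (S)-2-(3-methylbut-2-en-1-yl)cyclohexan-1-one | O=C1CCCC[C@H]1CC=C(C)C
F4 | step 1 | (S)-trimethyl{[6-(3-methylbut-2-en-1-yl)cyclohex-1-en-1-yl]oxy}silane | C[Si](C)(C)OC1=CCCC[C@H]1CC=C(C)C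
F5 | step 1 | (S)-6-(3-methylbut-2-en-1-yl)cyclohex-2-en-1-one | O=C1C=CCC[C@H]1CC=C(C)C
F6 | step 1 | (6S)-1-methyl-6-(3-methylbut-2-en-1-yl)cyclohex-2-en-1-ol (C1 epimers) | CC1(O)C=CCC[C@H]1CC=C(C)C
F7 | step 6 | 1-[(4R)-5,5-dimethyl-4,6-bis(3-methylbut-2-en-1-yl)cyclohex-1-en-1-yl]pyrrolidine (C6 epimers) | CC(C)=CCC1C(N2CCCC2)=CC[C@@H](CC=C(C)C)C1(C)C
F8 | step 6 | (1R,5R,7R)-8,8-dimethyl-1,7-bis(3-methylbut-2-en-1-yl)bicyclo[3.3.1]nonane-2,9-dione | [C@H]12C[C@@H](CC=C(C)C)C(C)(C)[C@](CC=C(C)C)(C(=O)CC1)C2=O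
F9 | step 6 | (1R,5S,7R)-8,8-dimethyl-1,7-bis(3-methylbut-2-en-1-yl)bicyclo[3.3.1]non-3-ene-2,9-dione | [C@H]12C[C@@H](CC=C(C)C)C(C)(C)[C@](CC=C(C)C)(C(=O)C=C1)C2=O
F10 | step 8 | (4R)-6-[(2E)-3,7-dimethylocta-2,6-dien-1-yl]-3,3-dimethyl-2,4-bis(3-methylbut-2-en-1-yl)cyclohexan-1-one (C2 and C6 epimers) | O=C1C(C/C=C(\C)CCC=C(C)C)C[C@@H](CC=C(C)C)C(C)(C)C1CC=C(C)C
F11 | step 8 | {[(4R)-2-[(2E)-3,7-dimethylocta-2,6-dien-1-yl]-5,5-dimethyl-4,6-bis(3-methylbut-2-en-1-yl)cyclohex-1-en-1-yl]oxy}trimethylsilane (C6 epimers) | C[Si](C)(C)OC1=C(C/C=C(\C)CCC=C(C)C)C[C@@H](CC=C(C)C)C(C)(C)C1CC=C(C)C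
F12 | step 8 | (1R,5S,7R)-5-[(2E)-3,7-dimethylocta-2,6-dien-1-yl]-4-hydroxy-8,8-dimethyl-1,7-bis(3-methylbut-2-en-1-yl)bicyclo[3.3.1]non-3-ene-2,9-dione | CC(C)=CCC/C(C)=C/C[C@]12C[C@@H](CC=C(C)C)C(C)(C)[C@](CC=C(C)C)(C(=O)C=C1O)C2=O
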